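## Retrosynthetic overview

1. The tetrahydropyran and the spiro N,O-ketal form last. The O–C(spiro) bond and the C-a–H bond arise together when the free C-d hydroxyl closes reversibly onto the azafulvene of an ansa-bridged hydroxy-prodiginine.
2. The C-a–ring B bond comes from a Tf2O-driven condensation of a 12-membered pyrrolophane ketone with 4-methoxy-2,2'-bipyrrole. This bipyrrole carries rings A and B and is made by Suzuki coupling from 4-methoxy-3-pyrrolin-2-one.
3. The macrocycle is closed by ring-closing metathesis and hydrogenation in the middle of the heptamethylene bridge.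
4. The key C-a–C-b bond is made by an Evans boron syn-aldol. The donor is the N-acyl oxazolidinone of (S)-4-silyloxypentanoic acid, with C-d from (S)-propylene oxide. The acceptor is 5-(pent-4-enyl)-1-tosylpyrrole-2-carbaldehyde. The aldol sets C-b, and the imide carbon becomes the first CH2 of the bridge.
5. Ring order: ring C (bought as pyrrole), then the macrocycle, then rings A and B (attached as the preformed bipyrrole), then the tetrahydropyran with the spiro centre.

Assumption: the SMILES is read as spiro centre R, C-a S, C-b S, C-d S; ring A = terminal pyrrole, ring B = methoxy-2H-pyrrole, ring C = bridged pyrrole, C-a = CH between spiro centre and ring C, C-b = neighbouring CH that carries the bridge, C-d = CH(CH3)–O; TBS = tert-butyldimethylsilyl, TES = triethylsilyl, Ts = 4-methylphenylsulfonyl.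

## Route

Step 1
Reactants: 1 (S)-propylene oxide; 2 allylmagnesium bromide
Product: 3 (S)-hex-5-en-2-ol
Conditions: CuI (10 mol %), THF, −30 to 0 °C; aqueous work-up
Reagents that add atoms: none
Why: Copper-catalysed SN2 opening of the epoxide by the Grignard reagent occurs only at the unsubstituted carbon, so the S carbinol centre (C-d) is carried over untouched from the chiral pool.

Step 2
Reactants: 3 (S)-hex-5-en-2-ol
Product: 4 (S)-tert-butyl(hex-5-en-2-yloxy)dimethylsilane
Conditions: TBSCl, imidazole, DMF, rt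
Reagents that add atoms: tert-butyldimethylsilyl chloride CC(C)(C)[Si](C)(C)Cl
Why: This is a standard Corey silylation of a secondary alcohol and does not involve the stereocentre.

Step 3
Reactants: 4 (S)-tert-butyl(hex-5-en-2-yloxy)dimethylsilane
Product: 5 (S)-4-(tert-butyldimethylsilyloxy)pentanoic acid
Conditions: RuCl3·xH2O (2 mol %), NaIO4 (4.1 equiv), MeCN/EtOAc/H2O, rt
Reagents that add atoms: sodium periodate [Na+].[O-]I(=O)(=O)=O; water O
Why: Sharpless ruthenium tetroxide cleavage turns the terminal alkene into the acid with loss of one carbon, and the silyl ether and C-d are inert to it.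

Step 4
Reactants: 5 (S)-4-(tert-butyldimethylsilyloxy)pentanoic acid; 6 (S)-4-benzyl-1,3-oxazolidin-2-one
Product: 8 (S)-4-benzyl-3-[(S)-4-(tert-butyldimethylsilyloxy)pentanoyl]-1,3-oxazolidin-2-one, via mixed pivalic anhydride 7 (not isolated)
Conditions: PivCl, Et3N, THF, −20 to 0 °C; then LiCl, 6, rt
Reagents that add atoms: none
Why: In this mixed-anhydride N-acylation the LiCl-activated oxazolidinone attacks the unhindered carbonyl of 7 without strong base, so no stereocentre is touched.

Step 5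
Reactants: 9 pent-4-enoic acid
Product: 10 S-(pyridin-2-yl) pent-4-enethioate
Conditions: 2,2'-dipyridyl disulfide, PPh3, toluene, rt
Reagents that add atoms: 2,2'-dipyridyl disulfide c1ccc(SSc2ccccn2)nc1
Why: The Mukaiyama redox condensation gives the activated thioester under neutral conditions that leave the alkene in place.

Step 6
Reactants: 11 pyrrole; 10 S-(pyridin-2-yl) pent-4-enethioate
Product: 13 1-(1H-pyrrol-2-yl)pent-4-en-1-one, via pyrrolylmagnesium chloride 12 (not isolated)
Conditions: 11 (3 equiv), MeMgCl (3 equiv), THF/toluene, 0 °C; then 10, −78 °C; aqueous work-up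
Reagents that add atoms: none
Why: C-acylation of the pyrrolyl Grignard reagent by a 2-pyridyl thioester runs through a magnesium chelate and gives only the 2-acylpyrrole.

Step 7
Reactants: 13 1-(1H-pyrrol-2-yl)pent-4-en-1-one
Product: 15 2-(pent-4-en-1-yl)-1H-pyrrole, via pyrrolyl carbinol 14 (not isolated)
Conditions: NaBH4 (excess), i-PrOH, reflux
Reagents that add atoms: none
Why: In this reductive deoxygenation of a 2-acylpyrrole, borohydride first gives carbinol 14, a second hydride then replaces its activated C–O bond, and the isolated alkene is not touched.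

Step 8
Reactants: 15 2-(pent-4-en-1-yl)-1H-pyrrole
Product: 17 5-(pent-4-en-1-yl)-1H-pyrrole-2-carbaldehyde, via iminium chloride 16 (not isolated)
Conditions: POCl3, DMF, ClCH2CH2Cl, 0 °C to rt; then aq. NaOH
Reagents that add atoms: N,N-dimethylformamide CN(C)C=O; water O
Why: Vilsmeier–Haack formylation attacks the only free alpha position of the 2-alkylpyrrole.

Step 9
Reactants: 17 5-(pent-4-en-1-yl)-1H-pyrrole-2-carbaldehyde
Product: 19 5-(pent-4-en-1-yl)-1-tosylpyrrole-2-carbaldehyde, via sodium pyrrolide 18 (not isolated)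
Conditions: NaH, THF, 0 °C; then TsCl, 0 °C to rt
Reagents that add atoms: 4-toluenesulfonyl chloride Cc1ccc(cc1)S(=O)(=O)Cl
Why: N-sulfonylation removes the acidic N–H, makes the aldehyde more electrophilic, and later keeps the pyrrolyl carbinol from ionising.

Step 10
Reactants: 8 (S)-4-benzyl-3-[(S)-4-(tert-butyldimethylsilyloxy)pentanoyl]-1,3-oxazolidin-2-one; 19 5-(pent-4-en-1-yl)-1-tosylpyrrole-2-carbaldehyde
Product: 22 (S)-4-benzyl-3-{(2S,4S)-4-(TBSO)-2-[(S)-hydroxy(5-pent-4-enyl-1-tosylpyrrol-2-yl)methyl]pentanoyl}-1,3-oxazolidin-2-one, via Z boron enolate 20 (not isolated), via boron aldolate 21 (not isolated)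
Conditions: Bu2BOTf (1.2 equiv), Et3N (1.4 equiv), CH2Cl2, 0 °C; 19, −78 to 0 °C; then pH 7 buffer, MeOH, 30 % H2O2, 0 °C
Reagents that add atoms: none
Why: In this Evans boron syn-aldol the Z enolate reacts through a Zimmerman–Traxler chair on the face away from the benzyl group, which joins the two fragments at the C-a–C-b bond and sets C-b as S (2S,3S adduct, whose carbinol centre is erased in step 16).

Step 11
Reactants: 22 syn-aldol adduct
Product: 23 O-triethylsilyl ether of 22 (2S,4S and carbinol S unchanged)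
Conditions: TESOTf, 2,6-lutidine, CH2Cl2, −78 to 0 °C
Reagents that add atoms: triethylsilyl trifluoromethanesulfonate CC[Si](CC)(CC)OS(=O)(=O)C(F)(F)F
Why: Silyl triflate silylation caps the hindered carbinol, which blocks retro-aldol and Grob-type fragmentation in the next steps, and TES can later be removed beside TBS.

Step 12
Reactants: 23 O-triethylsilyl ether of 22
Product: 24 (2R,4S)-4-(TBSO)-2-{(S)-[5-(pent-4-enyl)-1-tosylpyrrol-2-yl](triethylsilyloxy)methyl}pentan-1-ol
Conditions: LiBH4, THF/Et2O, 0 °C to rt; aqueous work-up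
Reagents that add atoms: none
Why: Reductive cleavage of the imide at its exocyclic carbonyl gives the primary alcohol without epimerising C-b (the descriptor changes only by priority) and returns the auxiliary.

Step 13
Reactants: 24 primary alcohol
Product: 25 2-[(1S,2S,4S)-4-(TBSO)-2-(iodomethyl)-1-(triethylsilyloxy)pentyl]-5-(pent-4-enyl)-1-tosylpyrrole
Conditions: I2, PPh3, imidazole, CH2Cl2, 0 °C to rt
Reagents that add atoms: iodine II
Why: Appel-type iodination under Garegg–Samuelsson conditions works on the primary alcohol under buffered conditions that both silyl ethers survive.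

Step 14
Reactants: 25 primary iodide; 2 allylmagnesium bromide
Product: 26 2-{(1S,2S)-2-[(S)-2-(TBSO)propyl]-1-(triethylsilyloxy)hex-5-enyl}-5-(pent-4-enyl)-1-tosylpyrrole
Conditions: 2 (3 equiv), CuI (20 mol %), THF, −30 to 0 °C
Reagents that add atoms: none
Why: Copper-catalysed Kochi-type sp3–sp3 coupling of a primary iodide with the reactive allyl Grignard reagent places the second terminal alkene three bonds from C-b, out of reach of conjugation with the later ketone.

Step 15
Reactants: 26 bis-silyl ether diene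
Product: 27 (1S,2S)-2-[(S)-2-(TBSO)propyl]-1-[5-(pent-4-enyl)-1-tosylpyrrol-2-yl]hex-5-en-1-ol
Conditions: PPTS (0.2 equiv), MeOH/CH2Cl2, 0 °C
Reagents that add atoms: none
Why: Acid-catalysed methanolysis cleaves TES about two orders of magnitude faster than TBS, and the N-tosyl group keeps the pyrrolyl carbinol from ionising.

Step 16
Reactants: 27 secondary alcohol
Product: 28 (S)-2-[(S)-2-(TBSO)propyl]-1-[5-(pent-4-enyl)-1-tosylpyrrol-2-yl]hex-5-en-1-one
Conditions: Dess–Martin periodinane, CH2Cl2, 0 °C to rt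
Reagents that add atoms: none
Why: Dess–Martin oxidation is non-basic, so the alpha centre C-b is not epimerised while C-a becomes the ketone carbon.

Step 17
Reactants: 28 N-tosyl ketone
Product: 29 (S)-2-[(S)-2-(TBSO)propyl]-1-[5-(pent-4-enyl)-1H-pyrrol-2-yl]hex-5-en-1-one
Conditions: LiOH·H2O (3 equiv), THF/H2O (4:1), 0 °C to rt, stopped at full conversion
Reagents that add atoms: none
Why: In this nucleophilic desulfonylation hydroxide attacks the activated N-sulfonyl group much faster than it enolises the hindered tertiary alpha C–H, and the acylpyrrolide that forms resists enolisation, so C-b holds.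

Step 18
Reactants: 29 N–H acylpyrrole diene
Product: 30 12-membered pyrrolophane enone-free alkene (ring C bridged from C-2 to C-5 by C(=O)–C-b–CH2CH2CH=CHCH2CH2CH2; C-b S; side chain (S)-2-(TBSO)propyl; E/Z mixture)
Conditions: second-generation Grubbs catalyst (5 mol %), 1,4-benzoquinone (10 mol %), CH2Cl2 (1 mM), reflux
Reagents that add atoms: none
Why: Ring-closing metathesis joins two unhindered terminal alkenes at high dilution with loss of ethene, on a substrate whose small N–H can point into the ring and whose alkenes are remote from C-b.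

Step 19
Reactants: 30 macrocyclic alkene
Product: 31 saturated pyrrolophane ketone (bridge C(=O)–C-b–(CH2)7; C-b S; side chain (S)-2-(TBSO)propyl)
Conditions: H2 (1 atm), Pd/C (10 wt %), EtOAc, rt
Reagents that add atoms: none
Why: Catalytic hydrogenation saturates the disubstituted alkene, which removes the E/Z issue, and the acylpyrrole (a vinylogous amide) is inert.

Step 20
Reactants: 32 4-methoxy-3-pyrrolin-2-one
Product: 33 tert-butyl 4-methoxy-2-oxo-2,5-dihydropyrrole-1-carboxylate
Conditions: Boc2O, DMAP (10 mol %), MeCN, rt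
Reagents that add atoms: di-tert-butyl dicarbonate CC(C)(C)OC(=O)OC(=O)OC(C)(C)C
Why: DMAP-catalysed N-acylation of the lactam acidifies the C-5 methylene and will stabilise the pyrrolyl triflate.

Step 21
Reactants: 33 N-Boc lactam
Product: 35 tert-butyl 4-methoxy-2-(trifluoromethylsulfonyloxy)pyrrole-1-carboxylate, via sodium 2-oxidopyrrole 34 (not isolated)
Conditions: NaHMDS, THF, −78 °C; PhNTf2, −78 to 0 °C
Reagents that add atoms: N-phenylbis(trifluoromethanesulfonimide) O=S(=O)(N(c1ccccc1)S(=O)(=O)C(F)(F)F)C(F)(F)F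
Why: Deprotonation at C-5 gives the aromatic dienolate (the same enolisation that gives 2-silyloxypyrroles), and the triflimide sulfonylates it on oxygen in a normal enol triflate formation.

Step 22
Reactants: 35 pyrrolyl triflate; 36 1-(tert-butoxycarbonyl)pyrrol-2-ylboronic acid
Product: 37 di-tert-butyl 4-methoxy-2,2'-bipyrrole-1,1'-dicarboxylate
Conditions: Pd(PPh3)4 (5 mol %), K2CO3, dioxane/H2O, 85 °C
Reagents that add atoms: none
Why: Suzuki–Miyaura coupling of a heteroaryl triflate with the standard ring A boronic acid forms the A–B bond regiospecifically.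

Step 23
Reactants: 37 bis-Boc bipyrrole
Product: 38 4-methoxy-1H,1'H-2,2'-bipyrrole
Conditions: NaOMe (0.3 equiv), MeOH/THF, rt, argon; used at once
Reagents that add atoms: none
Why: Pyrrole carbamates are activated acyl donors and undergo methanolysis under mild base.

Step 24
Reactants: 31 saturated pyrrolophane ketone; 38 4-methoxy-1H,1'H-2,2'-bipyrrole
Product: 40 O-TBS ansa-prodiginine (C-a=C-2 of ring B; drawn as the N–H···N bonded Z isomer; C-b S; C-d S), via azafulvene triflate 39 (not isolated)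
Conditions: Tf2O (1.1 equiv), 2,6-di-tert-butyl-4-methylpyridine (2.5 equiv), CH2Cl2, −78 to −20 °C; then 38 (1.3 equiv), −78 to 0 °C; aq. NaHCO3
Reagents that add atoms: none
Why: In this Vilsmeier–Haack-type condensation, O-triflation of the vinylogous amide makes C-a strongly electrophilic, the bipyrrole attacks through its most nucleophilic alpha carbon next to the methoxy group (the position at which it is also formylated), and loss of triflic acid gives the dipyrrin.

Step 25
Reactants: 40 O-TBS ansa-prodiginine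
Product: 42 premarineosin A (spiro centre R; C-a S; C-b S; C-d S), via hydroxy-prodiginine 41 (not isolated)
Conditions: HF·pyridine, pyridine, THF, 0 °C to rt; sat. aq. NaHCO3
Reagents that add atoms: none
Why: Fluoride frees the C-d alcohol, and the bridge-twisted meso-alkyl dipyrrin is then protonated at C-a and captured by the hydroxyl at C-2 of ring B (an intramolecular hydroalkoxylation, or spiro-N,O-ketalisation), a reversible closure in which the fixed C-b and C-d centres are expected to steer C-a and the spiro centre to the chair with ring C and the bridge trans-diequatorial and the C–N bond axial (anomeric effect), which is the S,R pair of the target.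

## Compound list

1 | (S)-propylene oxide | C[C@H]1CO1 | starting material
2 | allylmagnesium bromide | C=CC[Mg]Br | starting material
3 | (S)-hex-5-en-2-ol | C[C@H](O)CCC=C | intermediate
4 | (S)-tert-butyl(hex-5-en-2-yloxy)dimethylsilane | C[C@H](O[Si](C)(C)C(C)(C)C)CCC=C | intermediate
5 | (S)-4-(tert-butyldimethylsilyloxy)pentanoic acid | C[C@H](O[Si](C)(C)C(C)(C)C)CCC(=O)O | intermediate
6 | (S)-4-benzyl-1,3-oxazolidin-2-one | O=C1N[C@@H](Cc2ccccc2)CO1 | starting material
7 | mixed pivalic anhydride of 5 | C[C@H](O[Si](C)(C)C(C)(C)C)CCC(=O)OC(=O)C(C)(C)C | intermediate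
8 | (S)-4-benzyl-3-[(S)-4-(TBSO)pentanoyl]-1,3-oxazolidin-2-one | C[C@H](O[Si](C)(C)C(C)(C)C)CCC(=O)N1[C@@H](Cc2ccccc2)COC1=O | intermediate
9 | pent-4-enoic acid | C=CCCC(=O)O | starting material
10 | S-(pyridin-2-yl) pent-4-enethioate | C=CCCC(=O)Sc1ccccn1 | intermediate
11 | pyrrole | c1cc[nH]c1 | starting material
12 | pyrrol-1-ylmagnesium chloride | Cl[Mg]n1cccc1 | intermediate
13 | 1-(1H-pyrrol-2-yl)pent-4-en-1-one | C=CCCC(=O)c1ccc[nH]1 | intermediate
14 | 1-(1H-pyrrol-2-yl)pent-4-en-1-ol (racemic) | C=CCCC(O)c1ccc[nH]1 | intermediate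
15 | 2-(pent-4-en-1-yl)-1H-pyrrole | C=CCCCc1ccc[nH]1 | intermediate
16 | dimethyl{[5-(pent-4-enyl)-1H-pyrrol-2-yl]methylidene}ammonium chloride | C=CCCCc1ccc(C=[N+](C)C)[nH]1.[Cl-] | intermediate
17 | 5-(pent-4-en-1-yl)-1H-pyrrole-2-carbaldehyde | C=CCCCc1ccc(C=O)[nH]1 | intermediate
18 | sodium salt of 17 | C=CCCCc1ccc(C=O)[n-]1.[Na+] | intermediate
19 | 5-(pent-4-en-1-yl)-1-tosylpyrrole-2-carbaldehyde | C=CCCCc1ccc(C=O)n1S(=O)(=O)c1ccc(C)cc1 | intermediate
20 | Z dibutylboron enolate of 8 | C[C@H](O[Si](C)(C)C(C)(C)C)C/C=C(\OB(CCCC)CCCC)N1[C@@H](Cc2ccccc2)COC1=O | intermediate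
21 | dibutylboron aldolate of 22 | C[C@H](O[Si](C)(C)C(C)(C)C)C[C@H](C(=O)N1[C@@H](Cc2ccccc2)COC1=O)[C@H](OB(CCCC)CCCC)c1ccc(CCCC=C)n1S(=O)(=O)c1ccc(C)cc1 | intermediate
22 | Evans syn-aldol adduct (2S,4S; carbinol S; auxiliary S) | C[C@H](O[Si](C)(C)C(C)(C)C)C[C@H](C(=O)N1[C@@H](Cc2ccccc2)COC1=O)[C@H](O)c1ccc(CCCC=C)n1S(=O)(=O)c1ccc(C)cc1 | intermediate
23 | O-TES ether of 22 | C[C@H](O[Si](C)(C)C(C)(C)C)C[C@H](C(=O)N1[C@@H](Cc2ccccc2)COC1=O)[C@H](O[Si](CC)(CC)CC)c1ccc(CCCC=C)n1S(=O)(=O)c1ccc(C)cc1 | intermediate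
24 | (2R,4S)-4-(TBSO)-2-{(S)-[5-(pent-4-enyl)-1-tosylpyrrol-2-yl](TESO)methyl}pentan-1-ol | C[C@H](O[Si](C)(C)C(C)(C)C)C[C@H](CO)[C@H](O[Si](CC)(CC)CC)c1ccc(CCCC=C)n1S(=O)(=O)c1ccc(C)cc1 | intermediate
25 | 2-[(1S,2S,4S)-4-(TBSO)-2-(iodomethyl)-1-(TESO)pentyl]-5-(pent-4-enyl)-1-tosylpyrrole | C[C@H](O[Si](C)(C)C(C)(C)C)C[C@H](CI)[C@H](O[Si](CC)(CC)CC)c1ccc(CCCC=C)n1S(=O)(=O)c1ccc(C)cc1 | intermediate
26 | 2-{(1S,2S)-2-[(S)-2-(TBSO)propyl]-1-(TESO)hex-5-enyl}-5-(pent-4-enyl)-1-tosylpyrrole | C[C@H](O[Si](C)(C)C(C)(C)C)C[C@H](CCC=C)[C@H](O[Si](CC)(CC)CC)c1ccc(CCCC=C)n1S(=O)(=O)c1ccc(C)cc1 | intermediate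
27 | (1S,2S)-2-[(S)-2-(TBSO)propyl]-1-[5-(pent-4-enyl)-1-tosylpyrrol-2-yl]hex-5-en-1-ol | C[C@H](O[Si](C)(C)C(C)(C)C)C[C@H](CCC=C)[C@H](O)c1ccc(CCCC=C)n1S(=O)(=O)c1ccc(C)cc1 | intermediate
28 | (S)-2-[(S)-2-(TBSO)propyl]-1-[5-(pent-4-enyl)-1-tosylpyrrol-2-yl]hex-5-en-1-one | C[C@H](O[Si](C)(C)C(C)(C)C)C[C@H](CCC=C)C(=O)c1ccc(CCCC=C)n1S(=O)(=O)c1ccc(C)cc1 | intermediate
29 | (S)-2-[(S)-2-(TBSO)propyl]-1-[5-(pent-4-enyl)-1H-pyrrol-2-yl]hex-5-en-1-one | C[C@H](O[Si](C)(C)C(C)(C)C)C[C@H](CCC=C)C(=O)c1ccc(CCCC=C)[nH]1 | intermediate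
30 | unsaturated pyrrolophane ketone (C-b S, C-d S, E/Z mixture) | C[C@H](O[Si](C)(C)C(C)(C)C)C[C@@H]1CCC=CCCCc2ccc([nH]2)C1=O | intermediate
31 | saturated pyrrolophane ketone (C-b S, C-d S) | C[C@H](O[Si](C)(C)C(C)(C)C)C[C@@H]1CCCCCCCc2ccc([nH]2)C1=O | intermediate
32 | 4-methoxy-3-pyrrolin-2-one | COC1=CC(=O)NC1 | starting material
33 | tert-butyl 4-methoxy-2-oxo-2,5-dihydropyrrole-1-carboxylate | COC1=CC(=O)N(C(=O)OC(C)(C)C)C1 | intermediate
34 | sodium 1-Boc-4-methoxypyrrol-2-olate | COc1cc([O-])n(C(=O)OC(C)(C)C)c1.[Na+] | intermediate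
35 | tert-butyl 4-methoxy-2-(trifluoromethylsulfonyloxy)pyrrole-1-carboxylate | COc1cc(OS(=O)(=O)C(F)(F)F)n(C(=O)OC(C)(C)C)c1 | intermediate
36 | 1-(tert-butoxycarbonyl)pyrrol-2-ylboronic acid | CC(C)(C)OC(=O)n1cccc1B(O)O | starting material
37 | di-tert-butyl 4-methoxy-2,2'-bipyrrole-1,1'-dicarboxylate | COc1cc(-c2cccn2C(=O)OC(C)(C)C)n(C(=O)OC(C)(C)C)c1 | intermediate
38 | 4-methoxy-1H,1'H-2,2'-bipyrrole | COc1c[nH]c(-c2ccc[nH]2)c1 | intermediate
39 | azafulvene triflate of 31 (C-a bears OTf; ring C as 2H-pyrrol-2-ylidene) | C[C@H](O[Si](C)(C)C(C)(C)C)C[C@@H]1CCCCCCCC2=NC(C=C2)=C1OS(=O)(=O)C(F)(F)F | intermediate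
40 | O-TBS ansa-prodiginine (Z, C-b S, C-d S) | C[C@H](O[Si](C)(C)C(C)(C)C)C[C@@H]1CCCCCCCc2ccc([nH]2)/C1=C3\N=C(c4ccc[nH]4)C=C3OC | intermediate
41 | hydroxy ansa-prodiginine (Z, C-b S, C-d S) | C[C@H](O)C[C@@H]1CCCCCCCc2ccc([nH]2)/C1=C3\N=C(c4ccc[nH]4)C=C3OC | intermediate
42 | premarineosin A | COC1=CC(c2ccc[nH]2)=N[C@]12O[C@@H](C)C[C@@H]1CCCCCCCc3ccc([nH]3)[C@H]12 | target

## Step count and risks

Total step count: 25.
Longest linear sequence: 17 steps (9 → 10 → 13 → 15 → 17 → 19 → 22 → 23 → 24 → 25 → 26 → 27 → 28 → 29 → 30 → 31 → 40 → 42).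

**Step 18 (ring-closing metathesis of 29).**
- Risk: the conjugated, hydrogen-bonding acylpyrrole may hold the two chains apart and give oligomers instead of the 12-membered ring.
- Fallback, from 26 back to 31: the ring is closed while C-a is still sp3 and the nitrogen is already free.
- Compound 26 is detosylated with Mg turnings in MeOH (sonication, rt) to the N–H pyrrole diene F1.
- F1 is closed with the second-generation Grubbs catalyst at 1 mM to the macrocyclic alkene bis-silyl ether F2.
- H2 over Pd/C gives the saturated macrocyclic bis-silyl ether F3.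
- Bu4NF (1 equiv, THF, 0 °C) removes only the TES group to give the macrocyclic pyrrolyl carbinol F4.
- MnO2 in CH2Cl2, a neutral oxidant that avoids ionising the N–H carbinol, oxidises F4 to 31.

**Step 24 (condensation of 31 with 38).**
- Risk: the alpha-branched, bridged ketone may be triflated sluggishly, or may lose the C-b proton to give an enol triflate.
- Fallback, from 31 back to 40: the C-a–ring B bond is made at the alcohol oxidation level and the chromophore is installed afterwards.
- NaBH4 (MeOH/THF, 0 °C) gives the macrocyclic carbinol F5 as a mixture of C-a epimers.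
- Sc(OTf)3 (5 mol %, CH2Cl2, 0 °C) ionises F5 in the presence of 38 and gives, by Friedel–Crafts alkylation, the dipyrromethane F6.
- DDQ (1 equiv, CH2Cl2, 0 °C) dehydrogenates F6 to 40.

**Step 25 (desilylation and spiro closure).**
- Risk: this step decides two stereocentres at once. In the product chair the C-d methyl is axial and 1,3-diaxial to the nitrogen, so the thermodynamic margin over the spiro epimer, the open chromophore and a reversible five-membered ether at C-a is small.
- Fallback, from 31 (with 33 and 36) to 42: the spiro centre is built on a lactam, where no stabilised chromophore competes, and ring A is attached last.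
- Compound 33 is silylated (TBSOTf, Et3N, CH2Cl2) to the silyloxypyrrole F7.
- Ketone 31 is activated as in step 24 (Tf2O, 2,6-di-tert-butyl-4-methylpyridine) and trapped by F7 in a vinylogous Mukaiyama-type addition–elimination to give the ylidene lactam F8.
- Aqueous HF in MeCN followed by TFA in CH2Cl2 removes TBS and Boc and protonates the enamide at C-a. The hydroxyl captures the N-acyliminium ion to give the spiro lactam F9, equilibrated under the acid.
- Tf2O with 2,6-lutidine gives the spiro imidoyl triflate F10.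
- Suzuki coupling of F10 with 36 [Pd(PPh3)4, K2CO3, dioxane/H2O] gives N-Boc-premarineosin A F11.
- NaOMe in MeOH takes F11 to 42.

## Further compounds

F1 | step 18 | N–H pyrrole diene (26 without tosyl; 1S,2S, side chain S) | C[C@H](O[Si](C)(C)C(C)(C)C)C[C@H](CCC=C)[C@H](O[Si](CC)(CC)CC)c1ccc(CCCC=C)[nH]1
F2 | step 18 | macrocyclic alkene bis-silyl ether (E/Z mixture) | C[C@H](O[Si](C)(C)C(C)(C)C)C[C@@H]1CCC=CCCCc2ccc([nH]2)[C@H]1O[Si](CC)(CC)CC
F3 | step 18 | saturated macrocyclic bis-silyl ether | C[C@H](O[Si](C)(C)C(C)(C)C)C[C@@H]1CCCCCCCc2ccc([nH]2)[C@H]1O[Si](CC)(CC)CC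
F4 | step 18 | macrocyclic pyrrolyl carbinol (single C-a epimer) | C[C@H](O[Si](C)(C)C(C)(C)C)C[C@@H]1CCCCCCCc2ccc([nH]2)[C@H]1O
F5 | step 24 | macrocyclic carbinol (both C-a epimers) | C[C@H](O[Si](C)(C)C(C)(C)C)C[C@@H]1CCCCCCCc2ccc([nH]2)C1O
F6 | step 24 | dipyrromethane (both C-a epimers) | C[C@H](O[Si](C)(C)C(C)(C)C)C[C@@H]1CCCCCCCc2ccc([nH]2)C1c3[nH]c(-c4ccc[nH]4)cc3OC
F7 | step 25 | tert-butyl 2-(tert-butyldimethylsilyloxy)-4-methoxypyrrole-1-carboxylate | COc1cc(O[Si](C)(C)C(C)(C)C)n(C(=O)OC(C)(C)C)c1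
F8 | step 25 | N-Boc ylidene lactam (alkene geometry open) | C[C@H](O[Si](C)(C)C(C)(C)C)C[C@@H]1CCCCCCCc2ccc([nH]2)C1=C3N(C(=O)OC(C)(C)C)C(=O)C=C3OC
F9 | step 25 | spiro lactam | COC1=CC(=O)N[C@]12O[C@@H](C)C[C@@H]1CCCCCCCc3ccc([nH]3)[C@H]12
F10 | step 25 | spiro imidoyl triflate | COC1=CC(OS(=O)(=O)C(F)(F)F)=N[C@]12O[C@@H](C)C[C@@H]1CCCCCCCc3ccc([nH]3)[C@H]12
F11 | step 25 | N-Boc-premarineosin A (Boc on ring A) | COC1=CC(c2cccn2C(=O)OC(C)(C)C)=N[C@]12O[C@@H](C)C[C@@H]1CCCCCCCc3ccc([nH]3)[C@H]12
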